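**Retrosynthetic overview**
1. 24 ⇐ 23: ring-closing metathesis at C9=C10 closes the ten-membered carbocycle last, with the angelate already in place.
2. 23 ⇐ butenolide allylboronate 16 + acrolein: an acid-catalysed allylboration makes C7–C8, sets C7 and C8 and delivers the α-methylene lactone; the butenolide comes from an acrylate RCM.
3. C4=C5 (Z) and C6 ⇐ temporary silicon-tethered, desymmetrising RCM of penta-1,4-dien-3-ol on the C2-symmetric diol 5.
4. Diol 5 (C1, C3) ⇐ Shi double epoxidation of skipped diene 3, then epoxide-to-allylic-alcohol isomerisation; 3 ⇐ two C5 units.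
5. Ring order: temporary seven-membered dioxasilepine (step 5) → butenolide (step 7) → α-methylene-γ-butyrolactone (step 9) → ten-membered ring (step 11).

Assumption: C1–C15 are germacrane-type locants used only for orientation (lactone oxygen on C6, angelate on C8, hydroxyls on C1 and C3), and the ent-Shi ketone is taken to give the (S)-epoxide from each R–CH=CMe2 unit, as the usual Shi model predicts.

Step 1
Reactants: 1 1-bromo-3-methylbut-2-ene; 2 (2-methylprop-1-en-1-yl)magnesium bromide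
Product: 3 2,6-dimethylhepta-2,5-diene
Conditions: CuI (5 mol %), THF, −20 °C to rt
Reagents that add atoms: none
Why: Cu-catalysed SN2 allylic alkylation of the primary prenyl bromide by the alkenyl Grignard reagent joins the two C5 units at the unhindered α-carbon to give the skipped diene, no stereocentre being formed.

Step 2
Reactants: 3 2,6-dimethylhepta-2,5-diene
Product: 4 (3S)-3-{[(2S)-3,3-dimethyloxiran-2-yl]methyl}-2,2-dimethyloxirane
Conditions: ent-Shi ketone (L-fructose-derived, 60 mol %), KHSO5 (as Oxone), K2CO3, Bu4NHSO4, MeCN–CH2(OMe)2/aq. Na2B4O7–Na2EDTA (pH 10.5), 0 °C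
Reagents that add atoms: potassium peroxymonosulfate, [K+].[O-]S(=O)(=O)OO
Why: Shi asymmetric epoxidation (chiral dioxirane, spiro transition state) turns each trisubstituted alkene into the (S)-epoxide, which sets C1 and C3, and the double reaction on a symmetric diene raises the ee of the C2-symmetric product while leaving a separable meso isomer.

Step 3
Reactants: 4 (3S)-3-{[(2S)-3,3-dimethyloxiran-2-yl]methyl}-2,2-dimethyloxirane
Product: 5 (3S,5S)-2,6-dimethylhepta-1,6-diene-3,5-diol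
Conditions: Et2Al(TMP) (5 equiv, from LiTMP and Et2AlCl), toluene, 0 °C; aq. potassium sodium tartrate
Reagents that add atoms: none
Why: Base-mediated epoxide-to-allylic-alcohol isomerisation with an aluminium amide removes a methyl proton in a syn-elimination and breaks only the tertiary C–O bond, so both secondary C–O stereocentres are retained and two isopropenyl carbinols result.

Step 4
Reactants: 5 (3S,5S)-2,6-dimethylhepta-1,6-diene-3,5-diol; 6 penta-1,4-dien-3-ol
Product: 8 (3S,5S)-2,6-dimethyl-5-{[(penta-1,4-dien-3-yloxy)di(propan-2-yl)silyl]oxy}hepta-1,6-dien-3-ol, via chlorosilane 7 (not isolated)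
Conditions: 6, iPr2SiCl2, imidazole, CH2Cl2, 0 °C; then 5 (3 equiv, excess recovered), −20 °C to rt
Reagents that add atoms: dichlorodi(propan-2-yl)silane, CC(C)[Si](Cl)(Cl)C(C)C
Why: Stepwise silaketal formation (chlorosilane, then second alcohol) gives the mixed diisopropylsilyl ketal needed as a temporary tether, and because the diol is C2-symmetric either hydroxyl gives the same product while the excess diol suppresses double silylation.

Step 5
Reactants: 8 (3S,5S)-2,6-dimethyl-5-{[(penta-1,4-dien-3-yloxy)di(propan-2-yl)silyl]oxy}hepta-1,6-dien-3-ol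
Product: 10 (3S,5S,6Z,8R)-2,6-dimethyldeca-1,6,9-triene-3,5,8-triol, via dioxasilepine 9 (not isolated)
Conditions: second-generation Grubbs catalyst (5 mol %), CH2Cl2 (5 mM), 40 °C; then HF·pyridine, pyridine, THF, 0 °C
Reagents that add atoms: none
Why: Temporary silicon-tethered ring-closing metathesis closes a seven-membered dioxasilepine, which enforces the Z geometry of the new trisubstituted C4=C5 bond and selects one of the two diastereotopic vinyl groups so that the remaining vinyl and the C3 side chain are cis (both pseudo-equatorial in the forming ring), setting C6 by 1,4-induction before HF removes the tether.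

Step 6
Reactants: 10 (3S,5S,6Z,8R)-2,6-dimethyldeca-1,6,9-triene-3,5,8-triol; 11 2-(bromomethyl)prop-2-enoic acid
Product: 14 (3R,4Z)-5-[(4S,6S)-2-methyl-6-(prop-1-en-2-yl)-1,3,2-dioxaborinan-4-yl]hexa-1,4-dien-3-yl 2-(bromomethyl)prop-2-enoate, via triol methylboronate 12 (not isolated), via acid chloride 13 (not isolated)
Conditions: 10, MeB(OH)2, MgSO4, CH2Cl2, rt; separately 11, (COCl)2, cat. DMF, CH2Cl2, 0 °C; combine, 2,6-lutidine, −20 °C
Reagents that add atoms: methylboronic acid, CB(O)O; oxalyl chloride, O=C(Cl)C(=O)Cl (chlorine of intermediate 13 only)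
Why: Cyclic boronate formation ties the 1,3-diol into a six-membered ring (preferred over the seven-membered O3/O6 alternative) and leaves only the C6 hydroxyl free for esterification by the acid chloride with a hindered pyridine base that does not displace the allylic bromide.

Step 7
Reactants: 14 (3R,4Z)-5-[(4S,6S)-2-methyl-6-(prop-1-en-2-yl)-1,3,2-dioxaborinan-4-yl]hexa-1,4-dien-3-yl 2-(bromomethyl)prop-2-enoate
Product: 15 (5S)-3-(bromomethyl)-5-{(1Z)-2-[(4S,6S)-2-methyl-6-(prop-1-en-2-yl)-1,3,2-dioxaborinan-4-yl]prop-1-en-1-yl}furan-2(5H)-one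
Conditions: second-generation Hoveyda–Grubbs catalyst (5 mol %), toluene, 80 °C
Reagents that add atoms: none
Why: Ring-closing metathesis of the 2-substituted acrylate with the adjacent vinyl group gives the five-membered butenolide, the fastest closure available because the other alkenes are remote and 1,1-di- or trisubstituted, and C6 is untouched.

Step 8
Reactants: 15 (5S)-3-(bromomethyl)-5-{(1Z)-2-[(4S,6S)-2-methyl-6-(prop-1-en-2-yl)-1,3,2-dioxaborinan-4-yl]prop-1-en-1-yl}furan-2(5H)-one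
Product: 16 (5S)-5-{(1Z)-2-[(4S,6S)-2-methyl-6-(prop-1-en-2-yl)-1,3,2-dioxaborinan-4-yl]prop-1-en-1-yl}-3-[(4,4,5,5-tetramethyl-1,3,2-dioxaborolan-2-yl)methyl]furan-2(5H)-one
Conditions: Pd2(dba)3 (2.5 mol %), B2pin2, KOAc, DMSO, 40 °C
Reagents that add atoms: bis(pinacolato)diboron, CC1(C)OB(OC1(C)C)B1OC(C)(C)C(C)(C)O1
Why: Miyaura-type Pd-catalysed allylic borylation goes through a π-allyl complex that is borylated at the primary terminus, and opening of the lactone by β-acyloxy elimination is disfavoured because the ring C–O bond lies in the nodal plane of the allyl system.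

Step 9
Reactants: 16 (5S)-5-{(1Z)-2-[(4S,6S)-2-methyl-6-(prop-1-en-2-yl)-1,3,2-dioxaborinan-4-yl]prop-1-en-1-yl}-3-[(4,4,5,5-tetramethyl-1,3,2-dioxaborolan-2-yl)methyl]furan-2(5H)-one; 17 prop-2-enal
Product: 19 (4S,5S)-4-[(1R)-1-hydroxyprop-2-en-1-yl]-3-methylidene-5-{(1Z)-2-[(4S,6S)-2-methyl-6-(prop-1-en-2-yl)-1,3,2-dioxaborinan-4-yl]prop-1-en-1-yl}oxolan-2-one, via borate ester 18 (not isolated)
Conditions: (S)-3,3′-bis(2,4,6-triisopropylphenyl)-1,1′-binaphthyl-2,2′-diyl N-triflylphosphoramide (10 mol %), 17 (5 equiv), 4 Å MS, toluene, −20 °C to rt; pH 7 buffer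
Reagents that add atoms: none
Why: Proposed new method: a chiral Brønsted acid hydrogen-bonds to a boronate oxygen of the lactone-fused 2-carbonylallyl boronate so that this otherwise sluggish, electron-poor reagent adds to acrolein at low temperature through a closed six-membered chair, in which the ring-locked E-type γ-substituent gives the anti carbinol at C8, approach anti to the C5 side chain gives the trans lactone at C7, and the (S)-acid is the enantiomer expected to favour the same aldehyde Si face (matched pairing); the closest known reaction types are the chiral phosphoric acid-catalysed allylboration of aldehydes with allyl pinacol boronates and the Lewis or Brønsted acid-catalysed additions of acyclic 2-alkoxycarbonyl allylboronates.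

Step 10
Reactants: 19 (4S,5S)-4-[(1R)-1-hydroxyprop-2-en-1-yl]-3-methylidene-5-{(1Z)-2-[(4S,6S)-2-methyl-6-(prop-1-en-2-yl)-1,3,2-dioxaborinan-4-yl]prop-1-en-1-yl}oxolan-2-one; 20 (2Z)-2-methylbut-2-enoic acid
Product: 23 (1R)-1-[(2S,3S)-2-[(1Z,3S,5S)-3,5-dihydroxy-2,6-dimethylhepta-1,6-dien-1-yl]-4-methylidene-5-oxooxolan-3-yl]prop-2-en-1-yl (2Z)-2-methylbut-2-enoate, via mixed anhydride 21 (not isolated), via angelate boronate 22 (not isolated)
Conditions: 20, 2,4,6-Cl3C6H2COCl, Et3N, toluene, rt; then 19, 75 °C; then MeOH, 40 °C, repeated co-evaporation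
Reagents that add atoms: 2,4,6-trichlorobenzoyl chloride, O=C(Cl)c1c(Cl)cc(Cl)cc1Cl (atoms of intermediate 21 only)
Why: Yamaguchi-type mixed-anhydride esterification without DMAP acylates the only free hydroxyl without Z-to-E isomerisation of the angelate, and methanolysis then removes the boronate as volatile MeB(OMe)2.

Step 11
Reactants: 23 (1R)-1-[(2S,3S)-2-[(1Z,3S,5S)-3,5-dihydroxy-2,6-dimethylhepta-1,6-dien-1-yl]-4-methylidene-5-oxooxolan-3-yl]prop-2-en-1-yl (2Z)-2-methylbut-2-enoate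
Product: 24 (3aR,4R,5Z,7S,9S,10Z,11aS)-7,9-dihydroxy-6,10-dimethyl-3-methylidene-2-oxo-2,3,3a,4,7,8,9,11a-octahydrocyclodeca[b]furan-4-yl (2Z)-2-methylbut-2-enoate (CNP0152559.1)
Conditions: second-generation Hoveyda–Grubbs catalyst (2 × 10 mol %), 1,4-benzoquinone (20 mol %), toluene (0.5 mM), 80 °C
Reagents that add atoms: none
Why: Ring-closing metathesis between the C8 vinyl and C10 isopropenyl groups closes the ten-membered ring, with Z geometry at C9=C10 expected because (Z,Z)-cyclodeca-1,6-dienes are nearly strain-free, the existing Z-alkene and trans-lactone act as turn elements and the free allylic C1 hydroxyl assists the metathesis; no stereocentre is formed.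

**Compound list**
1 | 1-bromo-3-methylbut-2-ene | CC(C)=CCBr | starting material
2 | (2-methylprop-1-en-1-yl)magnesium bromide | CC(C)=C[Mg]Br | starting material
3 | 2,6-dimethylhepta-2,5-diene | CC(C)=CCC=C(C)C | intermediate
4 | (3S)-3-{[(2S)-3,3-dimethyloxiran-2-yl]methyl}-2,2-dimethyloxirane | CC1(C)O[C@H]1C[C@@H]1OC1(C)C | intermediate
5 | (3S,5S)-2,6-dimethylhepta-1,6-diene-3,5-diol | C=C(C)[C@@H](O)C[C@H](O)C(C)=C | intermediate
6 | penta-1,4-dien-3-ol | C=CC(O)C=C | starting material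
7 | chloro(penta-1,4-dien-3-yloxy)di(propan-2-yl)silane | C=CC(O[Si](Cl)(C(C)C)C(C)C)C=C | intermediate
8 | (3S,5S)-2,6-dimethyl-5-{[(penta-1,4-dien-3-yloxy)di(propan-2-yl)silyl]oxy}hepta-1,6-dien-3-ol | C=C(C)[C@@H](O[Si](C(C)C)(C(C)C)OC(C=C)C=C)C[C@H](O)C(C)=C | intermediate
9 | (2S)-1-[(4S,7R)-7-ethenyl-5-methyl-2,2-di(propan-2-yl)-4,7-dihydro-1,3,2-dioxasilepin-4-yl]-3-methylbut-3-en-2-ol | C=C[C@H]1O[Si](C(C)C)(C(C)C)O[C@@H](C[C@H](O)C(C)=C)/C(C)=C\1 | intermediate
10 | (3S,5S,6Z,8R)-2,6-dimethyldeca-1,6,9-triene-3,5,8-triol | C=C[C@@H](O)/C=C(/C)[C@@H](O)C[C@H](O)C(C)=C | intermediate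
11 | 2-(bromomethyl)prop-2-enoic acid | C=C(CBr)C(=O)O | starting material
12 | (3R,4Z)-5-[(4S,6S)-2-methyl-6-(prop-1-en-2-yl)-1,3,2-dioxaborinan-4-yl]hexa-1,4-dien-3-ol | C=C[C@@H](O)/C=C(/C)[C@@H]1C[C@@H](C(C)=C)OB(C)O1 | intermediate
13 | 2-(bromomethyl)prop-2-enoyl chloride | C=C(CBr)C(=O)Cl | intermediate
14 | (3R,4Z)-5-[(4S,6S)-2-methyl-6-(prop-1-en-2-yl)-1,3,2-dioxaborinan-4-yl]hexa-1,4-dien-3-yl 2-(bromomethyl)prop-2-enoate | C=C(CBr)C(=O)O[C@H](C=C)/C=C(/C)[C@@H]1C[C@@H](C(C)=C)OB(C)O1 | intermediate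
15 | (5S)-3-(bromomethyl)-5-{(1Z)-2-[(4S,6S)-2-methyl-6-(prop-1-en-2-yl)-1,3,2-dioxaborinan-4-yl]prop-1-en-1-yl}furan-2(5H)-one | BrCC1=C[C@@H](OC1=O)/C=C(/C)[C@@H]2C[C@@H](C(C)=C)OB(C)O2 | intermediate
16 | (5S)-5-{(1Z)-2-[(4S,6S)-2-methyl-6-(prop-1-en-2-yl)-1,3,2-dioxaborinan-4-yl]prop-1-en-1-yl}-3-[(4,4,5,5-tetramethyl-1,3,2-dioxaborolan-2-yl)methyl]furan-2(5H)-one | CC1(C)OB(CC2=C[C@@H](OC2=O)/C=C(/C)[C@@H]3C[C@@H](C(C)=C)OB(C)O3)OC1(C)C | intermediate
17 | prop-2-enal (acrolein) | C=CC=O | starting material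
18 | O-(4,4,5,5-tetramethyl-1,3,2-dioxaborolan-2-yl) ether of 19 (borate ester at the C8 oxygen, same configuration as 19) | C=C1C(=O)O[C@H]([C@@H]1[C@H](OB2OC(C)(C)C(C)(C)O2)C=C)/C=C(/C)[C@@H]3C[C@@H](C(C)=C)OB(C)O3 | intermediate
19 | (4S,5S)-4-[(1R)-1-hydroxyprop-2-en-1-yl]-3-methylidene-5-{(1Z)-2-[(4S,6S)-2-methyl-6-(prop-1-en-2-yl)-1,3,2-dioxaborinan-4-yl]prop-1-en-1-yl}oxolan-2-one | C=C1C(=O)O[C@H]([C@@H]1[C@H](O)C=C)/C=C(/C)[C@@H]2C[C@@H](C(C)=C)OB(C)O2 | intermediate
20 | (2Z)-2-methylbut-2-enoic acid (angelic acid) | C/C=C(/C)C(=O)O | starting material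
21 | (2Z)-2-methylbut-2-enoic 2,4,6-trichlorobenzoic anhydride | C/C=C(/C)C(=O)OC(=O)c1c(Cl)cc(Cl)cc1Cl | intermediate
22 | (1R)-1-[(2S,3S)-4-methylidene-2-{(1Z)-2-[(4S,6S)-2-methyl-6-(prop-1-en-2-yl)-1,3,2-dioxaborinan-4-yl]prop-1-en-1-yl}-5-oxooxolan-3-yl]prop-2-en-1-yl (2Z)-2-methylbut-2-enoate | C=C1C(=O)O[C@H]([C@@H]1[C@H](OC(=O)/C(C)=C\C)C=C)/C=C(/C)[C@@H]2C[C@@H](C(C)=C)OB(C)O2 | intermediate
23 | (1R)-1-[(2S,3S)-2-[(1Z,3S,5S)-3,5-dihydroxy-2,6-dimethylhepta-1,6-dien-1-yl]-4-methylidene-5-oxooxolan-3-yl]prop-2-en-1-yl (2Z)-2-methylbut-2-enoate | C=C1C(=O)O[C@H]([C@@H]1[C@H](OC(=O)/C(C)=C\C)C=C)/C=C(/C)[C@@H](O)C[C@H](O)C(C)=C | intermediate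
24 | (3aR,4R,5Z,7S,9S,10Z,11aS)-7,9-dihydroxy-6,10-dimethyl-3-methylidene-2-oxo-2,3,3a,4,7,8,9,11a-octahydrocyclodeca[b]furan-4-yl (2Z)-2-methylbut-2-enoate | C=C1C(=O)O[C@H]2/C=C(/C)[C@@H](O)C[C@H](O)/C(C)=C\[C@@H](OC(=O)/C(C)=C\C)[C@H]12 | target

**Step count**
Total steps: 11. Longest linear sequence: 11 (the route is fully linear).

**Three steps most likely to fail**

Step 11 (ten-membered ring by metathesis to a trisubstituted alkene; oligomerisation or no closure are the likely failures). The fallback sets out from 8 and comes back at 24, and moves the ring closure to the C7–C8 bond.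
- The free hydroxyl of 8 is silylated with chloro(prop-2-en-1-yloxy)di(propan-2-yl)silane F6 (from prop-2-en-1-ol and iPr2SiCl2) to give bis-silaketal F7.
- Second-generation Grubbs catalyst closes both seven-membered rings to bis-dioxasilepine F8, so that C4=C5 and C9=C10 are both Z and C6 is set as in step 5; HF·pyridine then frees tetraol F9.
- MeB(OH)2 masks the 1,3-diol as tetraol methylboronate F10, and TEMPO/PhI(OAc)2 oxidises only the primary allylic alcohol to Z-enal F11.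
- Acid chloride 13 acylates the C6 hydroxyl to ester F12, and second-generation Hoveyda–Grubbs catalyst gives bromomethylbutenolide enal F13.
- CrCl2 in dilute THF closes the ring by an intramolecular Nozaki–Hiyama allylation to macrocyclic alcohol F14.
- Mixed anhydride 21 and then methanol convert F14, by way of macrocyclic angelate boronate F15, into 24.

Step 9 (the proposed new acid-catalysed allylboration; the electron-poor boronate may not react or acrolein may polymerise). The fallback sets out from 15 and comes back at 19. Bromide 15 and 17 are combined with CrCl2 in THF at rt in a Nozaki–Hiyama allylation, which is known chemistry for allylic bromides and runs through the same closed chair to the anti, trans product. Steps 8 and 9 are then replaced by one step and no new compound is made (F0).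

Step 5 (diastereoselectivity of the substrate-controlled desymmetrisation). The fallback sets out from 5 and comes back at 10, and brings in C6 with a partner of fixed configuration instead.
- Diol 5 is tethered to (3S)-5-(trimethylsilyl)pent-1-en-4-yn-3-ol F1 (from 17 and ethynyltrimethylsilane by Me2Zn/ProPhenol alkynylation) through its chlorosilane F2, giving mixed silaketal F3.
- Second-generation Grubbs catalyst gives alkynyl dioxasilepine F4.
- TBAF removes the tether and the alkynyl silyl group to give enyne triol F5.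
- Semi-hydrogenation (H2, Pd/CaCO3 poisoned with Pb(OAc)2, quinoline) gives 10.

**Further compounds**
F1 | step 5 | (3S)-5-(trimethylsilyl)pent-1-en-4-yn-3-ol | C=C[C@H](O)C#C[Si](C)(C)C
F2 | step 5 | chloro{[(3S)-5-(trimethylsilyl)pent-1-en-4-yn-3-yl]oxy}di(propan-2-yl)silane | C=C[C@H](O[Si](Cl)(C(C)C)C(C)C)C#C[Si](C)(C)C
F3 | step 5 | (3S,5S)-2,6-dimethyl-5-{[di(propan-2-yl){[(3S)-5-(trimethylsilyl)pent-1-en-4-yn-3-yl]oxy}silyl]oxy}hepta-1,6-dien-3-ol | C=C(C)[C@@H](O[Si](C(C)C)(C(C)C)O[C@@H](C=C)C#C[Si](C)(C)C)C[C@H](O)C(C)=C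
F4 | step 5 | (2S)-3-methyl-1-[(4S,7S)-5-methyl-2,2-di(propan-2-yl)-7-[(trimethylsilyl)ethynyl]-4,7-dihydro-1,3,2-dioxasilepin-4-yl]but-3-en-2-ol | C[Si](C)(C)C#C[C@H]1O[Si](C(C)C)(C(C)C)O[C@@H](C[C@H](O)C(C)=C)/C(C)=C\1
F5 | step 5 | (3S,5S,6Z,8S)-2,6-dimethyldeca-1,6-dien-9-yne-3,5,8-triol | C#C[C@@H](O)/C=C(/C)[C@@H](O)C[C@H](O)C(C)=C
F0 | step 9 | none | none
F6 | step 11 | chloro(prop-2-en-1-yloxy)di(propan-2-yl)silane | C=CCO[Si](Cl)(C(C)C)C(C)C
F7 | step 11 | {[(3S,5S)-2,6-dimethyl-5-{[(penta-1,4-dien-3-yloxy)di(propan-2-yl)silyl]oxy}hepta-1,6-dien-3-yl]oxy}(prop-2-en-1-yloxy)di(propan-2-yl)silane | C=C(C)[C@@H](O[Si](C(C)C)(C(C)C)OC(C=C)C=C)C[C@H](O[Si](C(C)C)(C(C)C)OCC=C)C(C)=C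
F8 | step 11 | (4S,7R)-7-ethenyl-5-methyl-4-{[(4S)-5-methyl-2,2-di(propan-2-yl)-4,7-dihydro-1,3,2-dioxasilepin-4-yl]methyl}-2,2-di(propan-2-yl)-4,7-dihydro-1,3,2-dioxasilepine | C=C[C@H]1O[Si](C(C)C)(C(C)C)O[C@@H](C[C@@H]2O[Si](C(C)C)(C(C)C)OC/C=C\2C)/C(C)=C\1
F9 | step 11 | (2Z,4S,6S,7Z,9R)-3,7-dimethylundeca-2,7,10-triene-1,4,6,9-tetrol | C=C[C@@H](O)/C=C(/C)[C@@H](O)C[C@H](O)/C(C)=C\CO
F10 | step 11 | (2Z)-3-{(4S,6S)-6-[(2Z,4R)-4-hydroxyhexa-2,5-dien-2-yl]-2-methyl-1,3,2-dioxaborinan-4-yl}but-2-en-1-ol | C=C[C@@H](O)/C=C(/C)[C@@H]1C[C@@H](/C(C)=C\CO)OB(C)O1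
F11 | step 11 | (2Z)-3-{(4S,6S)-6-[(2Z,4R)-4-hydroxyhexa-2,5-dien-2-yl]-2-methyl-1,3,2-dioxaborinan-4-yl}but-2-enal | C=C[C@@H](O)/C=C(/C)[C@@H]1C[C@@H](/C(C)=C\C=O)OB(C)O1
F12 | step 11 | (3R,4Z)-5-{(4S,6S)-2-methyl-6-[(2Z)-4-oxobut-2-en-2-yl]-1,3,2-dioxaborinan-4-yl}hexa-1,4-dien-3-yl 2-(bromomethyl)prop-2-enoate | C=C(CBr)C(=O)O[C@H](C=C)/C=C(/C)[C@@H]1C[C@@H](/C(C)=C\C=O)OB(C)O1
F13 | step 11 | (2Z)-3-{(4S,6S)-6-[(1Z)-1-[(2S)-4-(bromomethyl)-5-oxo-2,5-dihydrofuran-2-yl]prop-1-en-2-yl]-2-methyl-1,3,2-dioxaborinan-4-yl}but-2-enal | BrCC1=C[C@@H](OC1=O)/C=C(/C)[C@@H]2C[C@@H](/C(C)=C\C=O)OB(C)O2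
F14 | step 11 | 24 lacking the angeloyl group (free C8 hydroxyl) and with the C1 and C3 oxygens bridged as the cyclic methylboronate, configuration as in 24 | C=C1C(=O)O[C@H]2/C=C(/C)[C@@H]3C[C@H](OB(C)O3)/C(C)=C\[C@@H](O)[C@H]12
F15 | step 11 | 24 with the C1 and C3 oxygens bridged as the cyclic methylboronate | C=C1C(=O)O[C@H]2/C=C(/C)[C@@H]3C[C@H](OB(C)O3)/C(C)=C\[C@@H](OC(=O)/C(C)=C\C)[C@H]12
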